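The trimer is cut at its two methylene bridges into an acylfilicinic-acid ring A carrying the quaternary stereocentre, butanoylphloroglucinol (ring B) and a 2,2-dimethyl-2H-chromene (ring C); each bridge is later formed by adding ring B to a quinone methide released from a Mannich base. Everything rests on the pyran of ring C: its O1–C2(CH3)2–C3=C4–C4a=C8a array is the valence isomer of a cis-dienone. Condensing 3-methylbut-2-enal with a butanoylphloroglucinol whose para oxygen is tosylated gives that 1-oxatriene, which closes by oxa-6π electrocyclisation, forming the O1–C2 bond at the oxygen ortho to the ketone. Ring A's stereocentre is set by palladium-catalysed asymmetric dearomative geranylation.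

Key step: step 3

Remark 1: ring A is a β-triketone; it is drawn throughout in the enol form of the target structure, and the descriptor (4R) refers to that form.
Remark 2: the sense of induction of the chiral diphosphine in step 9 cannot be predicted with certainty for this nucleophile; the ligand enantiomer to be used is the one that delivers the (4R) product.

Step 1
Reactants: 1 benzene-1,3,5-triol (phloroglucinol); 2 butanoyl chloride
Product: 3 1-(2,4,6-trihydroxyphenyl)butan-1-one
Conditions: AlCl3 (3.5 equiv), PhNO2, 0 → 60 °C; aq. HCl work-up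
Reagents that add atoms: butanoyl chloride (2), CCCC(Cl)=O
Why: Friedel–Crafts C-acylation of the threefold-symmetric, highly activated triol should stop at the mono-ketone because the acyl group and its AlCl3 chelate deactivate the ring towards a second acylation.

Step 2
Reactants: 3 1-(2,4,6-trihydroxyphenyl)butan-1-one; 4 4-methylbenzenesulfonyl chloride (1.0 equiv)
Product: 5 4-butanoyl-3,5-dihydroxyphenyl 4-methylbenzenesulfonate
Conditions: K2CO3 (1.1 equiv), acetone, 0 °C → rt
Reagents that add atoms: 4-methylbenzenesulfonyl chloride (4), Cc1ccc(cc1)S(Cl)(=O)=O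
Why: Chemoselective O-sulfonylation, since the two hydroxyls ortho to the ketone are held in hydrogen bonds to the carbonyl and the more acidic, unchelated para hydroxyl should react first with one equivalent of the chloride.

Step 3
Reactants: 5 4-butanoyl-3,5-dihydroxyphenyl 4-methylbenzenesulfonate; 6 3-methylbut-2-enal (1.5 equiv)
Product: 8 8-butanoyl-7-hydroxy-2,2-dimethyl-2H-chromen-5-yl 4-methylbenzenesulfonate, via oxatriene 7 (not isolated)
Conditions: ethylenediammonium diacetate (20 mol %), toluene, 110 °C, 4 Å molecular sieves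
Reagents that add atoms: 3-methylbut-2-enal (6), CC(C)=CC=O
Why: The amine salt converts 6 into an iminium ion that is attacked by C3 of 5 (ortho to one free hydroxyl and para to the other; C3 and C5 are equivalent), and loss of the amine and of water gives the (Z)-1-oxatriene 7, an ortho-quinone methide whose carbonyl oxygen is the former phenol oxygen next to the butanoyl-bearing carbon. Thermal disrotatory oxa-6π electrocyclisation of 7 then joins this oxygen to the dimethyl-substituted diene terminus, which forms the O1–C2 bond, closes the 2H-pyran and restores the aromaticity of ring C. The closest known reaction type is the domino Knoevenagel/oxa-6π chromenylation (formal [3+3] annulation) of resorcinols and acylphloroglucinols with α,β-unsaturated aldehydes. The single ring that forms is six-membered and closes in a pericyclic 6π mode; C2 carries two methyl groups, so no stereocentre is created. The step needs regioselection between the two oxygens that flank the new C4a–C4 bond, and the substrate secures it: the oxygen para to the ketone is a sulfonate ester and cannot become the carbonyl of an oxatriene, so only the oxygen ortho to the butanoyl group can close and the 8-acyl rather than the 6-acyl chromene must result. A second annulation is held back by the limited amount of 6 and by the remaining hydroxyl being locked in a hydrogen bond to the ketone.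

Step 4
Reactants: 8 8-butanoyl-7-hydroxy-2,2-dimethyl-2H-chromen-5-yl 4-methylbenzenesulfonate
Product: 9 1-(5,7-dihydroxy-2,2-dimethyl-2H-chromen-8-yl)butan-1-one
Conditions: KOH (2.5 equiv), MeOH–H2O, 60 °C, argon; then aq. HCl to pH 3
Reagents that add atoms: none
Why: Saponification of the electron-poor aryl sulfonate by attack of hydroxide at sulfur should free the 5-hydroxyl while the base-stable chromene and aryl ketone remain untouched.

Step 5
Reactants: 9 1-(5,7-dihydroxy-2,2-dimethyl-2H-chromen-8-yl)butan-1-one; 10 N,N-dimethylmethyleneiminium iodide (1.1 equiv)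
Product: 11 1-{6-[(dimethylamino)methyl]-5,7-dihydroxy-2,2-dimethyl-2H-chromen-8-yl}butan-1-one
Conditions: K2CO3 (1.1 equiv), MeCN, 0 °C → rt
Reagents that add atoms: N,N-dimethylmethyleneiminium iodide (10), C=[N+](C)C.[I-]
Why: Mannich aminomethylation with the preformed iminium salt should occur at C6, the only unsubstituted aromatic carbon, which is activated by both flanking hydroxyls.

Step 6
Reactants: 11 1-{6-[(dimethylamino)methyl]-5,7-dihydroxy-2,2-dimethyl-2H-chromen-8-yl}butan-1-one; 3 1-(2,4,6-trihydroxyphenyl)butan-1-one (3 equiv)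
Product: 13 1-[3-({8-butanoyl-5,7-dihydroxy-2,2-dimethyl-2H-chromen-6-yl}methyl)-2,4,6-trihydroxyphenyl]butan-1-one, via ortho-quinone methide 12 (not isolated)
Conditions: 1,4-dioxane, 100 °C, argon sweep
Reagents that add atoms: none
Why: Thermal loss of dimethylamine from the ortho-hydroxybenzylamine should give ortho-quinone methide 12, which is trapped by Michael-type C-alkylation of 3 at one of its two equivalent free ring carbons, the excess of 3 suppressing double alkylation.

Step 7
Reactants: 14 2-methylbenzene-1,3,5-triol; 15 acetic anhydride (1.1 equiv)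
Product: 16 1-(2,4,6-trihydroxy-3-methylphenyl)ethan-1-one
Conditions: BF3·OEt2, 0 → 60 °C; then aq. NaOAc
Reagents that add atoms: acetic anhydride (15), CC(=O)OC(C)=O
Why: Friedel–Crafts acetylation promoted by BF3 at one of the two equivalent free carbons of the symmetric triol, the difluoroboron chelate of the product ketone disfavouring a second acetylation.

Step 8
Reactants: 16 1-(2,4,6-trihydroxy-3-methylphenyl)ethan-1-one; 10 N,N-dimethylmethyleneiminium iodide (1.1 equiv)
Product: 17 1-{3-[(dimethylamino)methyl]-2,4,6-trihydroxy-5-methylphenyl}ethan-1-one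
Conditions: K2CO3 (1.1 equiv), MeCN, 0 °C → rt
Reagents that add atoms: N,N-dimethylmethyleneiminium iodide (10), C=[N+](C)C.[I-]
Why: Mannich aminomethylation at the only remaining ring CH installs the future bridge carbon and at the same time blocks this position against C-allylation in step 9.

Step 9
Reactants: 17 1-{3-[(dimethylamino)methyl]-2,4,6-trihydroxy-5-methylphenyl}ethan-1-one; 18 (2E)-3,7-dimethylocta-2,6-dien-1-yl acetate (geranyl acetate, 1.1 equiv)
Product: 19 (4R)-2-acetyl-6-[(dimethylamino)methyl]-4-[(2E)-3,7-dimethylocta-2,6-dien-1-yl]-3,5-dihydroxy-4-methylcyclohexa-2,5-dien-1-one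
Conditions: Pd2(dba)3·CHCl3 (2.5 mol %), trans-N,N'-bis[2-(diphenylphosphanyl)benzoyl]cyclohexane-1,2-diamine (7.5 mol %, the enantiomer that gives (4R)-19), K2CO3 (1.0 equiv), degassed THF, 0 °C → rt
Reagents that add atoms: geranyl acetate (18), CC(=O)OC/C=C(\C)CCC=C(C)C
Why: Tsuji–Trost asymmetric allylic dearomatisation, in which the phenolate of 17 should attack the unsubstituted terminus of the π-geranyl complex of palladium through its methyl-bearing ring carbon (the other alkyl-bearing carbon is shielded and deactivated by the ammoniomethyl group), with the (E)-alkene retained and the C2-symmetric diphosphine differentiating the two faces of the planar nucleophile so that the quaternary stereocentre is set under catalyst control.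

Step 10
Reactants: 19 (4R)-2-acetyl-6-[(dimethylamino)methyl]-4-[(2E)-3,7-dimethylocta-2,6-dien-1-yl]-3,5-dihydroxy-4-methylcyclohexa-2,5-dien-1-one; 13 1-[3-({8-butanoyl-5,7-dihydroxy-2,2-dimethyl-2H-chromen-6-yl}methyl)-2,4,6-trihydroxyphenyl]butan-1-one (1.1 equiv)
Product: 21 (4R)-2-acetyl-6-{[3-butanoyl-5-({8-butanoyl-5,7-dihydroxy-2,2-dimethyl-2H-chromen-6-yl}methyl)-2,4,6-trihydroxyphenyl]methyl}-4-[(2E)-3,7-dimethylocta-2,6-dien-1-yl]-3,5-dihydroxy-4-methylcyclohexa-2,5-dien-1-one (CNP0103039.1), via methylene triketone 20 (not isolated)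
Conditions: THF, 50 °C, argon sweep
Reagents that add atoms: none
Why: Retro-Mannich (E1cB) loss of dimethylamine from the β-triketone Mannich base should give the exocyclic enone 20 under mild heating, and conjugate addition of the single free aromatic carbon of ring B in 13 followed by rearomatisation forms the second methylene bridge without touching the quaternary stereocentre.

Compound list
1 | benzene-1,3,5-triol (phloroglucinol) | Oc1cc(O)cc(O)c1 | starting material
2 | butanoyl chloride | CCCC(Cl)=O | starting material
3 | 1-(2,4,6-trihydroxyphenyl)butan-1-one | CCCC(=O)c1c(O)cc(O)cc1O | intermediate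
4 | 4-methylbenzenesulfonyl chloride | Cc1ccc(cc1)S(Cl)(=O)=O | starting material
5 | 4-butanoyl-3,5-dihydroxyphenyl 4-methylbenzenesulfonate | CCCC(=O)c1c(O)cc(OS(=O)(=O)c2ccc(C)cc2)cc1O | intermediate
6 | 3-methylbut-2-enal | CC(C)=CC=O | starting material
7 | (6Z)-4-butanoyl-5-hydroxy-2-(3-methylbut-2-en-1-ylidene)-3-oxocyclohexa-4,6-dien-1-yl 4-methylbenzenesulfonate (1-oxatriene, ortho-quinone methide) | O=C1/C(=C\C=C(C)C)C(OS(=O)(=O)c2ccc(C)cc2)=CC(O)=C1C(=O)CCC | intermediate (not isolated)
8 | 8-butanoyl-7-hydroxy-2,2-dimethyl-2H-chromen-5-yl 4-methylbenzenesulfonate | CCCC(=O)c1c(O)cc(OS(=O)(=O)c2ccc(C)cc2)c2C=CC(C)(C)Oc12 | intermediate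
9 | 1-(5,7-dihydroxy-2,2-dimethyl-2H-chromen-8-yl)butan-1-one | CCCC(=O)c1c(O)cc(O)c2C=CC(C)(C)Oc12 | intermediate
10 | N,N-dimethylmethyleneiminium iodide | C=[N+](C)C.[I-] | starting material
11 | 1-{6-[(dimethylamino)methyl]-5,7-dihydroxy-2,2-dimethyl-2H-chromen-8-yl}butan-1-one | CCCC(=O)c1c(O)c(CN(C)C)c(O)c2C=CC(C)(C)Oc12 | intermediate
12 | 8-butanoyl-7-hydroxy-2,2-dimethyl-6-methylidene-2H-chromen-5(6H)-one (ortho-quinone methide) | CCCC(=O)C1=C(O)C(=C)C(=O)C2=C1OC(C)(C)C=C2 | intermediate (not isolated)
13 | 1-[3-({8-butanoyl-5,7-dihydroxy-2,2-dimethyl-2H-chromen-6-yl}methyl)-2,4,6-trihydroxyphenyl]butan-1-one | CCCC(=O)c1c(O)cc(O)c(Cc2c(O)c3C=CC(C)(C)Oc3c(C(=O)CCC)c2O)c1O | intermediate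
14 | 2-methylbenzene-1,3,5-triol | Cc1c(O)cc(O)cc1O | starting material
15 | acetic anhydride | CC(=O)OC(C)=O | starting material
16 | 1-(2,4,6-trihydroxy-3-methylphenyl)ethan-1-one | CC(=O)c1c(O)cc(O)c(C)c1O | intermediate
17 | 1-{3-[(dimethylamino)methyl]-2,4,6-trihydroxy-5-methylphenyl}ethan-1-one | CC(=O)c1c(O)c(C)c(O)c(CN(C)C)c1O | intermediate
18 | (2E)-3,7-dimethylocta-2,6-dien-1-yl acetate (geranyl acetate) | CC(=O)OC/C=C(\C)CCC=C(C)C | starting material
19 | (4R)-2-acetyl-6-[(dimethylamino)methyl]-4-[(2E)-3,7-dimethylocta-2,6-dien-1-yl]-3,5-dihydroxy-4-methylcyclohexa-2,5-dien-1-one | CN(C)CC1=C(O)[C@@](C)(C/C=C(\C)CCC=C(C)C)C(O)=C(C(C)=O)C1=O | intermediate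
20 | 2-acetyl-4-[(2E)-3,7-dimethylocta-2,6-dien-1-yl]-3-hydroxy-4-methyl-6-methylidenecyclohex-2-ene-1,5-dione, C4 arranged in space as in 19 (formally 4S in this keto form because C5 is now a ketone) | C=C1C(=O)[C@@](C)(C/C=C(\C)CCC=C(C)C)C(O)=C(C(C)=O)C1=O | intermediate (not isolated)
21 | (4R)-2-acetyl-6-{[3-butanoyl-5-({8-butanoyl-5,7-dihydroxy-2,2-dimethyl-2H-chromen-6-yl}methyl)-2,4,6-trihydroxyphenyl]methyl}-4-[(2E)-3,7-dimethylocta-2,6-dien-1-yl]-3,5-dihydroxy-4-methylcyclohexa-2,5-dien-1-one (CNP0103039.1) | CCCC(=O)c1c(O)c(CC2=C(O)[C@@](C)(C/C=C(\C)CCC=C(C)C)C(O)=C(C(C)=O)C2=O)c(O)c(Cc2c(O)c3c(c(C(=O)CCC)c2O)OC(C)(C)C=C3)c1O | target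

Total step count: 10.
Longest linear sequence: 7 steps (steps 1–6 and step 10); steps 7–9 form the second branch, which joins at step 10.

Steps most likely to fail

Step 9. The chiral palladium complex may discriminate the two faces of the flat, almost symmetric phenolate poorly, or allylation may drift to oxygen, to nitrogen or to the aminomethyl-bearing carbon. The fallback replaces catalyst control by a traceless chiral amine and separation of diastereomers, and sets out from 16. Mannich condensation of 16 with aqueous formaldehyde and (S)-N-methyl-1-phenylethanamine in EtOH at rt should give 1-[2,4,6-trihydroxy-3-methyl-5-({methyl[(1S)-1-phenylethyl]amino}methyl)phenyl]ethan-1-one F1. Dearomative geranylation of F1 with 18 under achiral zerovalent-palladium catalysis (Pd(PPh3)4, K2CO3, THF, rt) should give two diastereomers, (4R)-2-acetyl-4-[(2E)-3,7-dimethylocta-2,6-dien-1-yl]-3,5-dihydroxy-4-methyl-6-({methyl[(1S)-1-phenylethyl]amino}methyl)cyclohexa-2,5-dien-1-one F2 and its (4S) diastereomer F3, to be separated by crystallisation or chromatography; F3 is set aside. F2, warmed with 13 under the conditions of step 10, should expel the amine auxiliary via 20 and come back to the route at 21.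

Step 3. The carbon–carbon condensation of the sulfonate-deactivated ring with the enal may be too slow, so that self-condensation of the enal or attack of the amine catalyst on the sulfonate takes over. The fallback reaches the same oxatriene by a sigmatropic route and sets out from 5. O-Alkylation of one of the two equivalent hydroxyls of 5 with 3-chloro-3-methylbut-1-yne (DBU, catalytic CuCl2, MeCN, 0 °C) should give 4-butanoyl-3-hydroxy-5-[(2-methylbut-3-yn-2-yl)oxy]phenyl 4-methylbenzenesulfonate F4. Heating F4 in xylene at 140 °C should trigger an aromatic propargyl Claisen rearrangement to the only free ortho carbon and give 4-butanoyl-3,5-dihydroxy-2-(3-methylbuta-1,2-dien-1-yl)phenyl 4-methylbenzenesulfonate F5. A 1,5-hydrogen shift in F5 leads to the same oxatriene 7 and, by the same oxa-6π closure at the oxygen ortho to the ketone, to 8, where the route is rejoined.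

Step 10. The methylene triketone 20 may dimerise by hetero-Diels–Alder reaction or be intercepted by its own side chain faster than the hindered nucleophile 13 adds, and the liberated amine may promote retro-Michael scrambling of the bridge already present in 13. The fallback reverses the order in which the bridges are made and sets out from 19 and 3. Warming 19 with a threefold excess of the small, unhindered 3 (THF, 50 °C) should give, via 20, (4R)-2-acetyl-6-[(3-butanoyl-2,4,6-trihydroxyphenyl)methyl]-4-[(2E)-3,7-dimethylocta-2,6-dien-1-yl]-3,5-dihydroxy-4-methylcyclohexa-2,5-dien-1-one F6. Heating F6 with 11 in 1,4-dioxane at 100 °C should generate 12, which is captured by the only free carbon of ring B, and the route is rejoined at 21.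

Further compounds
F1 | step 9 | 1-[2,4,6-trihydroxy-3-methyl-5-({methyl[(1S)-1-phenylethyl]amino}methyl)phenyl]ethan-1-one | CC(=O)c1c(O)c(C)c(O)c(CN(C)[C@@H](C)c2ccccc2)c1O
F2 | step 9 | (4R)-2-acetyl-4-[(2E)-3,7-dimethylocta-2,6-dien-1-yl]-3,5-dihydroxy-4-methyl-6-({methyl[(1S)-1-phenylethyl]amino}methyl)cyclohexa-2,5-dien-1-one | CN([C@@H](C)c1ccccc1)CC1=C(O)[C@@](C)(C/C=C(\C)CCC=C(C)C)C(O)=C(C(C)=O)C1=O
F3 | step 9 | (4S)-2-acetyl-4-[(2E)-3,7-dimethylocta-2,6-dien-1-yl]-3,5-dihydroxy-4-methyl-6-({methyl[(1S)-1-phenylethyl]amino}methyl)cyclohexa-2,5-dien-1-one | CN([C@@H](C)c1ccccc1)CC1=C(O)[C@](C)(C/C=C(\C)CCC=C(C)C)C(O)=C(C(C)=O)C1=O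
F4 | step 3 | 4-butanoyl-3-hydroxy-5-[(2-methylbut-3-yn-2-yl)oxy]phenyl 4-methylbenzenesulfonate | CCCC(=O)c1c(O)cc(OS(=O)(=O)c2ccc(C)cc2)cc1OC(C)(C)C#C
F5 | step 3 | 4-butanoyl-3,5-dihydroxy-2-(3-methylbuta-1,2-dien-1-yl)phenyl 4-methylbenzenesulfonate | CCCC(=O)c1c(O)cc(OS(=O)(=O)c2ccc(C)cc2)c(C=C=C(C)C)c1O
F6 | step 10 | (4R)-2-acetyl-6-[(3-butanoyl-2,4,6-trihydroxyphenyl)methyl]-4-[(2E)-3,7-dimethylocta-2,6-dien-1-yl]-3,5-dihydroxy-4-methylcyclohexa-2,5-dien-1-one | CCCC(=O)c1c(O)cc(O)c(CC2=C(O)[C@@](C)(C/C=C(\C)CCC=C(C)C)C(O)=C(C(C)=O)C2=O)c1O
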